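**Retrosynthetic overview**
1. Target 23 ⇐ 22 by Markovnikov hydration of a 2-methylallyl side chain (last step, no protecting groups).
2. 22 ⇐ iodide 19 + enal triflate 14 in a one-flask (3+3) annulation: Negishi coupling forms C7–C6, then carbene-catalysed hydroacylation of the exocyclic methylene forms C4–C3a and the 3a-methyl group.
3. Enabling feature: in the cyclohexenone ring (C3a, C4, C5, C6, C7, C7a) the C4 ketone is bonded to the methyl-bearing quaternary C3a next to quaternary C7a (retron of an aldehyde C–H addition across a 2-methylidenecyclopentane), and the tetrasubstituted C5=C6 enone carries the sp3 carbon C7 on its β-carbon (retron of an alkyl coupling to a β-keto-ester enol triflate).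
4. 14 ⇐ acid 7 + ester 8 (C-acylation, Z-enol triflate, reduction, oxidation); 7 ⇐ phenol 1 by ortho-quinone methide alkylation and enantioselective Wacker-type cyclisation/carbonylation; 19 ⇐ β-keto ester 15 by asymmetric methylation, methylenation, reduction, iodination.
5. Ring order: cyclopentane (bought with 15), chroman oxygen ring (step 3), cyclohexenone (step 13).

Key step: step 13

Assumption: the bicyclic ketone is numbered as 1,2,3,3a,7,7a-hexahydro-4H-inden-4-one (C4 carbonyl, C5 and C6 enone carbons, C7 ring CH2, C3a and C7a methyl-bearing ring-fusion carbons), and in steps 3 and 9 the enantiomer of the chiral ligand or catalyst that gives the drawn configuration is used.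

**Route**

Step 1
Reactants: 1 4-methoxy-2-methylphenol
Product: 2 2-[(dimethylamino)methyl]-4-methoxy-6-methylphenol
Conditions: aq. CH2O, aq. Me2NH, EtOH, 25→60 °C
Reagents that add atoms: formaldehyde C=O; dimethylamine CNC
Why: Phenolic Mannich reaction: the iminium ion formed from formaldehyde and dimethylamine attacks the only free ortho position of the phenol (the para position is blocked by the methoxy group).

Step 2
Reactants: 2 2-[(dimethylamino)methyl]-4-methoxy-6-methylphenol
Product: 5 4-methoxy-2-methyl-6-(3-methylbut-3-en-1-yl)phenol, via ammonium iodide 3 (not isolated), via ortho-quinone methide 4 (not isolated)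
Conditions: MeI, THF, 25 °C; then CH2=C(CH3)CH2MgCl (3 equiv), −78→25 °C; aq. NH4Cl
Reagents that add atoms: 2-methylallylmagnesium chloride C=C(C)C[Mg]Cl
Why: Quaternisation turns the amine into a leaving group, the magnesium phenoxide expels trimethylamine to give ortho-quinone methide 4, and the allylic Grignard reagent adds 1,4 to its exocyclic methylene (conjugate addition to an ortho-quinone methide), which restores the aromatic ring.

Step 3
Reactants: 5 4-methoxy-2-methyl-6-(3-methylbut-3-en-1-yl)phenol
Product: 6 methyl 2-[(2R)-6-methoxy-2,8-dimethyl-3,4-dihydro-2H-chromen-2-yl]acetate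
Conditions: Pd(OCOCF3)2 (5 mol%), 2,2′-bis(4-benzyl-4,5-dihydrooxazol-2-yl)-1,1′-binaphthyl (Bn-BOXAX, 20 mol%), p-benzoquinone, CO (1 atm), MeOH, 25 °C
Reagents that add atoms: carbon monoxide [C-]#[O+]; methanol CO
Why: Enantioselective domino Wacker-type oxypalladation/carbonylation: divalent palladium bound to the chiral bis(oxazoline) ligand activates the 1,1-disubstituted alkene for 6-exo attack of the phenol oxygen, which sets the tertiary ether centre under ligand control, and the resulting neopentyl-type alkylpalladium species, which has no β-hydrogen, inserts CO and is cleaved by methanol.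

Step 4
Reactants: 6 methyl 2-[(2R)-6-methoxy-2,8-dimethyl-3,4-dihydro-2H-chromen-2-yl]acetate
Product: 7 2-[(2R)-6-methoxy-2,8-dimethyl-3,4-dihydro-2H-chromen-2-yl]acetic acid
Conditions: LiOH, THF/MeOH/H2O, 25 °C; then aq. HCl to pH 3
Reagents that add atoms: lithium hydroxide [Li+].[OH-]
Why: Saponification of the methyl ester by hydroxide (acyl substitution), which does not touch the quaternary stereocentre.

Step 5
Reactants: 7 2-[(2R)-6-methoxy-2,8-dimethyl-3,4-dihydro-2H-chromen-2-yl]acetic acid; 8 ethyl 4-methylpent-4-enoate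
Product: 11 ethyl 4-[(2R)-6-methoxy-2,8-dimethyl-3,4-dihydro-2H-chromen-2-yl]-2-(2-methylprop-2-en-1-yl)-3-oxobutanoate, via acyl imidazole 9 (not isolated), via lithium enolate 10 (not isolated)
Conditions: 7, 1,1′-carbonyldiimidazole, THF, 25 °C; separately 8 (2.2 equiv), LiN(i-Pr)2, THF, −78 °C; then 9 added at −78 °C; aq. NH4Cl
Reagents that add atoms: none
Why: Claisen-type C-acylation of an ester enolate by an acyl imidazole; the second equivalent of enolate deprotonates the β-keto ester as it forms, which stops over-addition and keeps the base-sensitive β-aryloxy ketone as its inert 1,3-dicarbonyl enolate.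

Step 6
Reactants: 11 ethyl 4-[(2R)-6-methoxy-2,8-dimethyl-3,4-dihydro-2H-chromen-2-yl]-2-(2-methylprop-2-en-1-yl)-3-oxobutanoate
Product: 12 ethyl (2Z)-4-[(2R)-6-methoxy-2,8-dimethyl-3,4-dihydro-2H-chromen-2-yl]-2-(2-methylprop-2-en-1-yl)-3-{[(trifluoromethyl)sulfonyl]oxy}but-2-enoate
Conditions: NaH, Et2O/THF, 0 °C; then (CF3SO2)2O, −78→0 °C
Reagents that add atoms: trifluoromethanesulfonic anhydride O=S(=O)(OS(=O)(=O)C(F)(F)F)C(F)(F)F
Why: O-Triflation of the sodium enolate of the β-keto ester, in which chelation of sodium by both carbonyl oxygens fixes the enolate so that the triflate ends up cis to the ester group (Z).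

Step 7
Reactants: 12 ethyl (2Z)-4-[(2R)-6-methoxy-2,8-dimethyl-3,4-dihydro-2H-chromen-2-yl]-2-(2-methylprop-2-en-1-yl)-3-{[(trifluoromethyl)sulfonyl]oxy}but-2-enoate
Product: 13 (2Z)-4-hydroxy-1-[(2R)-6-methoxy-2,8-dimethyl-3,4-dihydro-2H-chromen-2-yl]-3-(2-methylprop-2-en-1-yl)but-2-en-2-yl trifluoromethanesulfonate
Conditions: i-Bu2AlH (2.5 equiv), CH2Cl2, −78 °C; aq. potassium sodium tartrate
Reagents that add atoms: none
Why: 1,2-Reduction of the conjugated ester to the allylic alcohol by the aluminium hydride at low temperature, which leaves the vinyl triflate and the alkene geometry intact.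

Step 8
Reactants: 13 (2Z)-4-hydroxy-1-[(2R)-6-methoxy-2,8-dimethyl-3,4-dihydro-2H-chromen-2-yl]-3-(2-methylprop-2-en-1-yl)but-2-en-2-yl trifluoromethanesulfonate
Product: 14 (2Z)-3-formyl-1-[(2R)-6-methoxy-2,8-dimethyl-3,4-dihydro-2H-chromen-2-yl]-5-methylhexa-2,5-dien-2-yl trifluoromethanesulfonate
Conditions: Dess–Martin periodinane, CH2Cl2, 0→25 °C
Reagents that add atoms: none
Why: Dess–Martin oxidation of the primary allylic alcohol to the aldehyde under neutral conditions, which avoids base-induced opening of the chroman ring and isomerisation of the alkene.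

Step 9
Reactants: 15 tert-butyl 2-oxocyclopentane-1-carboxylate
Product: 16 tert-butyl (1R)-1-methyl-2-oxocyclopentane-1-carboxylate
Conditions: MeI, chiral N-spiro bis(3,3′-diaryl-1,1′-binaphthyl-2,2′-dimethylene)ammonium bromide (1 mol%), K2CO3, toluene/H2O, 0 °C
Reagents that add atoms: iodomethane CI
Why: Asymmetric phase-transfer alkylation of a β-keto ester: the chiral ammonium cation pairs with the enolate and shields one of its faces, so that methylation sets the quaternary centre as 1R.

Step 10
Reactants: 16 tert-butyl (1R)-1-methyl-2-oxocyclopentane-1-carboxylate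
Product: 17 tert-butyl (1R)-1-methyl-2-methylidenecyclopentane-1-carboxylate
Conditions: Ph3PCH3Br, KN(SiMe3)2, toluene, 0→80 °C
Reagents that add atoms: methyltriphenylphosphonium bromide C[P+](c1ccccc1)(c1ccccc1)c1ccccc1.[Br-]
Why: Wittig methylenation of the ketone by a salt-free non-stabilised ylide; the adjacent carbon is quaternary, so the stereocentre cannot epimerise.

Step 11
Reactants: 17 tert-butyl (1R)-1-methyl-2-methylidenecyclopentane-1-carboxylate
Product: 18 [(1R)-1-methyl-2-methylidenecyclopentyl]methanol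
Conditions: LiAlH4, Et2O, 0→35 °C; H2O/aq. NaOH work-up
Reagents that add atoms: none
Why: Hydride reduction of the ester to the primary alcohol, with the isolated alkene and the stereocentre untouched.

Step 12
Reactants: 18 [(1R)-1-methyl-2-methylidenecyclopentyl]methanol
Product: 19 (1R)-1-(iodomethyl)-1-methyl-2-methylidenecyclopentane
Conditions: I2, PPh3, imidazole, toluene, 80 °C
Reagents that add atoms: iodine [I][I]
Why: Appel-type iodination through the alkoxyphosphonium iodide; the substitution takes place at the primary carbon and is slow but clean for a neopentyl-type alcohol at elevated temperature.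

Step 13
Reactants: 19 (1R)-1-(iodomethyl)-1-methyl-2-methylidenecyclopentane; 14 (2Z)-3-formyl-1-[(2R)-6-methoxy-2,8-dimethyl-3,4-dihydro-2H-chromen-2-yl]-5-methylhexa-2,5-dien-2-yl trifluoromethanesulfonate
Product: 22 (3aS,7aS)-6-{[(2R)-6-methoxy-2,8-dimethyl-3,4-dihydro-2H-chromen-2-yl]methyl}-3a,7a-dimethyl-5-(2-methylprop-2-en-1-yl)-1,2,3,3a,7,7a-hexahydro-4H-inden-4-one, via alkylzinc iodide 20 (not isolated), via coupled enal 21 (not isolated)
Conditions: 19, Zn dust, LiCl, THF, 50 °C; then 14, Pd(OAc)2 (4 mol%), 2-dicyclohexylphosphino-2′,6′-dimethoxybiphenyl (8 mol%), THF, 25 °C; then TMEDA, 2-mesityl-6,7-dihydro-5H-pyrrolo[2,1-c][1,2,4]triazol-2-ium chloride (20 mol%), DBU (40 mol%), 1,4-dioxane, 100 °C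
Reagents that add atoms: none
Why: Proposed new method: zinc inserts into the carbon–iodine bond of 19 and the alkylzinc iodide 20 undergoes a stereoretentive Negishi coupling with the (Z)-enol triflate 14 (oxidative addition of zerovalent palladium, transmetalation, reductive elimination), which forms the C7–C6 bond and places the cyclopentylmethyl arm cis to the formyl group in 21; the triazolylidene carbene then adds to the aldehyde and the resulting Breslow intermediate delivers its acyl carbon to the ring carbon of the exocyclic methylene and its O–H hydrogen to the terminal CH2 in a concerted Conia-ene-type step, which forms the C4–C3a bond, turns =CH2 into the angular methyl group and releases the carbene. The closest known reactions are the Negishi coupling of alkylzinc halides with stereodefined enol triflates of β-keto esters and the carbene-catalysed intramolecular hydroacylation of unactivated 1,1-disubstituted alkenes that gives 3,3-disubstituted chroman-4-ones; new are the merger of the two in one flask and the use of an enal-derived Breslow intermediate. The cyclohexenone ring is closed in the 6-exo-trig mode, the acyl carbon attacking the ring carbon of an alkene whose CH2 terminus stays outside the new ring. The new quaternary stereocentre C3a is controlled by the existing C7a centre, because the one-carbon tether can only reach the alkene face syn to the CH2 arm, so the ring fusion is cis and the two methyl groups lie on the same face. The step needs retention of the enol triflate geometry (given by the stereospecific coupling), bond formation at the substituted alkene carbon (a six-membered transition structure against a seven-membered one), reaction at the exocyclic methylene in preference to the 2-methylallyl alkene (which could only close a four-membered ring) and acyl-anion in preference to homoenolate reactivity (the β-carbon of the enal is fully substituted and no alcohol is present).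

Step 14
Reactants: 22 (3aS,7aS)-6-{[(2R)-6-methoxy-2,8-dimethyl-3,4-dihydro-2H-chromen-2-yl]methyl}-3a,7a-dimethyl-5-(2-methylprop-2-en-1-yl)-1,2,3,3a,7,7a-hexahydro-4H-inden-4-one
Product: 23 (3aS,7aS)-5-(2-hydroxy-2-methylpropyl)-6-{[(2R)-6-methoxy-2,8-dimethyl-3,4-dihydro-2H-chromen-2-yl]methyl}-3a,7a-dimethyl-1,2,3,3a,7,7a-hexahydro-4H-inden-4-one
Conditions: Co(acac)2 (20 mol%), PhSiH3, O2 (1 atm), i-PrOH, 25 °C
Reagents that add atoms: dioxygen O=O
Why: Mukaiyama hydration: a cobalt hydride transfers a hydrogen atom to the terminal carbon of the 1,1-disubstituted alkene, the tertiary radical is trapped by O2 and the peroxide is reduced by the silane to the tertiary alcohol (Markovnikov), while the tetrasubstituted electron-poor enone alkene is too hindered to react.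

**Compound list**
1 | 4-methoxy-2-methylphenol | COc1ccc(O)c(C)c1 | starting material
2 | 2-[(dimethylamino)methyl]-4-methoxy-6-methylphenol | COc1cc(C)c(O)c(CN(C)C)c1 | intermediate
3 | (2-hydroxy-5-methoxy-3-methylphenyl)-N,N,N-trimethylmethanaminium iodide | COc1cc(C)c(O)c(C[N+](C)(C)C)c1.[I-] | intermediate
4 | 4-methoxy-2-methyl-6-methylidenecyclohexa-2,4-dien-1-one (ortho-quinone methide) | COC1=CC(=C)C(=O)C(C)=C1 | intermediate
5 | 4-methoxy-2-methyl-6-(3-methylbut-3-en-1-yl)phenol | COc1cc(C)c(O)c(CCC(C)=C)c1 | intermediate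
6 | methyl 2-[(2R)-6-methoxy-2,8-dimethyl-3,4-dihydro-2H-chromen-2-yl]acetate | COc1cc(C)c2c(c1)CC[C@](C)(CC(=O)OC)O2 | intermediate
7 | 2-[(2R)-6-methoxy-2,8-dimethyl-3,4-dihydro-2H-chromen-2-yl]acetic acid | COc1cc(C)c2c(c1)CC[C@](C)(CC(=O)O)O2 | intermediate
8 | ethyl 4-methylpent-4-enoate | CCOC(=O)CCC(C)=C | starting material
9 | 1-(1H-imidazol-1-yl)-2-[(2R)-6-methoxy-2,8-dimethyl-3,4-dihydro-2H-chromen-2-yl]ethan-1-one | COc1cc(C)c2c(c1)CC[C@](C)(CC(=O)n1ccnc1)O2 | intermediate
10 | lithium enolate of ethyl 4-methylpent-4-enoate (lithium 1-ethoxy-4-methylpenta-1,4-dien-1-olate) | CCOC(O[Li])=CCC(C)=C | intermediate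
11 | ethyl 4-[(2R)-6-methoxy-2,8-dimethyl-3,4-dihydro-2H-chromen-2-yl]-2-(2-methylprop-2-en-1-yl)-3-oxobutanoate (both epimers at C2 of the butanoate) | COc1cc(C)c2c(c1)CC[C@](C)(CC(=O)C(CC(C)=C)C(=O)OCC)O2 | intermediate
12 | ethyl (2Z)-4-[(2R)-6-methoxy-2,8-dimethyl-3,4-dihydro-2H-chromen-2-yl]-2-(2-methylprop-2-en-1-yl)-3-{[(trifluoromethyl)sulfonyl]oxy}but-2-enoate | COc1cc(C)c2c(c1)CC[C@](C)(C/C(OS(=O)(=O)C(F)(F)F)=C(\CC(C)=C)C(=O)OCC)O2 | intermediate
13 | (2Z)-4-hydroxy-1-[(2R)-6-methoxy-2,8-dimethyl-3,4-dihydro-2H-chromen-2-yl]-3-(2-methylprop-2-en-1-yl)but-2-en-2-yl trifluoromethanesulfonate | COc1cc(C)c2c(c1)CC[C@](C)(C/C(OS(=O)(=O)C(F)(F)F)=C(\CC(C)=C)CO)O2 | intermediate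
14 | (2Z)-3-formyl-1-[(2R)-6-methoxy-2,8-dimethyl-3,4-dihydro-2H-chromen-2-yl]-5-methylhexa-2,5-dien-2-yl trifluoromethanesulfonate | COc1cc(C)c2c(c1)CC[C@](C)(C/C(OS(=O)(=O)C(F)(F)F)=C(\CC(C)=C)C=O)O2 | intermediate
15 | tert-butyl 2-oxocyclopentane-1-carboxylate | CC(C)(C)OC(=O)C1CCCC1=O | starting material
16 | tert-butyl (1R)-1-methyl-2-oxocyclopentane-1-carboxylate | O=C1CCC[C@@]1(C)C(=O)OC(C)(C)C | intermediate
17 | tert-butyl (1R)-1-methyl-2-methylidenecyclopentane-1-carboxylate | C=C1CCC[C@@]1(C)C(=O)OC(C)(C)C | intermediate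
18 | [(1R)-1-methyl-2-methylidenecyclopentyl]methanol | C=C1CCC[C@@]1(C)CO | intermediate
19 | (1R)-1-(iodomethyl)-1-methyl-2-methylidenecyclopentane | C=C1CCC[C@@]1(C)CI | intermediate
20 | iodido{[(1R)-1-methyl-2-methylidenecyclopentyl]methyl}zinc | C=C1CCC[C@@]1(C)C[Zn]I | intermediate
21 | (2E)-4-[(2R)-6-methoxy-2,8-dimethyl-3,4-dihydro-2H-chromen-2-yl]-2-(2-methylprop-2-en-1-yl)-3-{[(1S)-1-methyl-2-methylidenecyclopentyl]methyl}but-2-enal | COc1cc(C)c2c(c1)CC[C@](C)(C/C(C[C@]3(C)CCCC3=C)=C(\CC(C)=C)C=O)O2 | intermediate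
22 | (3aS,7aS)-6-{[(2R)-6-methoxy-2,8-dimethyl-3,4-dihydro-2H-chromen-2-yl]methyl}-3a,7a-dimethyl-5-(2-methylprop-2-en-1-yl)-1,2,3,3a,7,7a-hexahydro-4H-inden-4-one | COc1cc(C)c2c(c1)CC[C@](C)(CC1=C(CC(C)=C)C(=O)[C@@]3(C)CCC[C@@]3(C)C1)O2 | intermediate
23 | (3aS,7aS)-5-(2-hydroxy-2-methylpropyl)-6-{[(2R)-6-methoxy-2,8-dimethyl-3,4-dihydro-2H-chromen-2-yl]methyl}-3a,7a-dimethyl-1,2,3,3a,7,7a-hexahydro-4H-inden-4-one (CNP0224132.1) | COc1cc(C)c2c(c1)CC[C@](C)(CC1=C(CC(C)(C)O)C(=O)[C@@]3(C)CCC[C@@]3(C)C1)O2 | target

**Step count and risks**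
Total steps: 14. Longest linear sequence: 10 steps (steps 1 to 8, then 13 and 14).

Steps most likely to fail:

Step 13 (proposed new method). The carbene may be sequestered by zinc or palladium residues. The enal-derived Breslow intermediate may be diverted into β-protonation. The base may also deprotonate the γ-CH2 next to the chroman and open the oxygen ring. In each case the sequence would stall after the coupling. The fallback uses known reactions, sets out from 12 and 19 and comes back at 22. The zinc reagent 20 is coupled with the ester triflate 12 (Pd(OAc)2 and the same biaryl phosphine, THF, 25 °C; the Negishi coupling of stereodefined β-keto ester enol triflates) to give ethyl (2E)-4-[(2R)-6-methoxy-2,8-dimethyl-3,4-dihydro-2H-chromen-2-yl]-2-(2-methylprop-2-en-1-yl)-3-{[(1S)-1-methyl-2-methylidenecyclopentyl]methyl}but-2-enoate F1. Reduction with i-Bu2AlH at −78 °C should give (2E)-4-[(2R)-6-methoxy-2,8-dimethyl-3,4-dihydro-2H-chromen-2-yl]-2-(2-methylprop-2-en-1-yl)-3-{[(1S)-1-methyl-2-methylidenecyclopentyl]methyl}but-2-en-1-ol F2. Dess–Martin oxidation then gives the enal 21, now isolated and purified. The ring is closed by the nickel-catalysed intramolecular alkene hydroacylation known for ortho-alkenyl benzaldehydes (Ni(cod)2, 1,3-bis(2,6-diisopropylphenyl)imidazol-2-ylidene, mesitylene, 130 °C). Zerovalent nickel couples the carbonyl carbon with the substituted alkene carbon through an oxanickelacycle, without free carbene, base or homoenolate, and should give 22.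

Step 9. Facial discrimination in the ion-pair alkylation may be too weak, and an enantiomerically impure quaternary centre cannot be corrected later (it would give diastereomers after step 13). The fallback is a chiral-enamine alkylation, setting out from 15 and coming back at 16. Compound 15 is condensed with tert-butyl L-valinate (toluene, reflux, water removal) to give the enamino ester tert-butyl 2-{[(2S)-1-tert-butoxy-3-methyl-1-oxobutan-2-yl]amino}cyclopent-1-ene-1-carboxylate F3. Deprotonation with LiN(i-Pr)2 and methylation with MeI, in the solvent and additive combination that directs the electrophile to the face giving 1R, should give the imine tert-butyl (1R)-2-{[(2S)-1-tert-butoxy-3-methyl-1-oxobutan-2-yl]imino}-1-methylcyclopentane-1-carboxylate F4. Mild aqueous acid hydrolyses it to 16.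

Step 14. Hydrogen-atom transfer may also reach the enone (conjugate reduction or α-oxygenation), or radical oxygenation may occur at the allylic CH2 groups. The fallback is ionic and sets out from 22 and comes back at 23. Oxymercuration (Hg(OAc)2, THF/H2O, 25 °C) of the 1,1-disubstituted alkene, the only nucleophilic alkene present, gives acetato{3-[(3aS,7aS)-6-{[(2R)-6-methoxy-2,8-dimethyl-3,4-dihydro-2H-chromen-2-yl]methyl}-3a,7a-dimethyl-4-oxo-2,3,3a,4,7,7a-hexahydro-1H-inden-5-yl]-2-hydroxy-2-methylpropyl}mercury F5. Brief demercuration with NaBH4 in aq. NaOH at 0 °C should give 23.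

Further compounds
F1 | step 13 | ethyl (2E)-4-[(2R)-6-methoxy-2,8-dimethyl-3,4-dihydro-2H-chromen-2-yl]-2-(2-methylprop-2-en-1-yl)-3-{[(1S)-1-methyl-2-methylidenecyclopentyl]methyl}but-2-enoate | COc1cc(C)c2c(c1)CC[C@](C)(C/C(C[C@]3(C)CCCC3=C)=C(\CC(C)=C)C(=O)OCC)O2
F2 | step 13 | (2E)-4-[(2R)-6-methoxy-2,8-dimethyl-3,4-dihydro-2H-chromen-2-yl]-2-(2-methylprop-2-en-1-yl)-3-{[(1S)-1-methyl-2-methylidenecyclopentyl]methyl}but-2-en-1-ol | COc1cc(C)c2c(c1)CC[C@](C)(C/C(C[C@]3(C)CCCC3=C)=C(\CC(C)=C)CO)O2
F3 | step 9 | tert-butyl 2-{[(2S)-1-tert-butoxy-3-methyl-1-oxobutan-2-yl]amino}cyclopent-1-ene-1-carboxylate | CC(C)[C@H](NC1=C(CCC1)C(=O)OC(C)(C)C)C(=O)OC(C)(C)C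
F4 | step 9 | tert-butyl (1R)-2-{[(2S)-1-tert-butoxy-3-methyl-1-oxobutan-2-yl]imino}-1-methylcyclopentane-1-carboxylate | CC(C)[C@H](N=C1CCC[C@@]1(C)C(=O)OC(C)(C)C)C(=O)OC(C)(C)C
F5 | step 14 | acetato{3-[(3aS,7aS)-6-{[(2R)-6-methoxy-2,8-dimethyl-3,4-dihydro-2H-chromen-2-yl]methyl}-3a,7a-dimethyl-4-oxo-2,3,3a,4,7,7a-hexahydro-1H-inden-5-yl]-2-hydroxy-2-methylpropyl}mercury (both epimers at the carbinol carbon) | COc1cc(C)c2c(c1)CC[C@](C)(CC1=C(CC(C)(O)C[Hg]OC(C)=O)C(=O)[C@@]3(C)CCC[C@@]3(C)C1)O2
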